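The data were computed from invented constants; noise was put on by code.

We have two questions, a row of end amounts of Q and its shape, and the runs below to answer them from.

all flasks: L 0.050 M
- east: J 0.0082 M; run made earlier
- south-east: J 0.13 M; run made earlier
- alpha: J 0.00600 M; time 6.0 min; volume of the second phase over the first 0.25
- epsilon: J 0.0120 M; time 6.0 min; volume of the second phase over the first 0.25
- delta: J 0.0250 M; time 6.0 min; volume of the second phase over the first 0.25
- beta: J 0.0500 M; time 6.0 min; volume of the second phase over the first 0.25
- theta: J 0.100 M; time 6.0 min; volume of the second phase over the first 0.25

| run | time / min | Q / % | L / % |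
|---|---|---|---|
| east | 0.667 | 2.1 | 97.8 |
| east | 1.33 | 4.4 | 94.4 |
| east | 2.00 | 4.8 | 92.0 |
| east | 3.00 | 5.3 | 88.5 |
| east | 4.00 | 5.0 | 87.5 |
| south-east | 0.667 | 24.4 | 70.6 |
| south-east | 1.33 | 36.9 | 38.5 |
| south-east | 2.00 | 33.7 | 21.6 |
| south-east | 3.00 | 22.0 | 8.9 |
| south-east | 4.00 | 13.1 | 3.3 |

(standard deviation of a reading: 0.3 percentage points)

- amount of Q at the end, in percent of the L charged for alpha, epsilon, delta, beta, theta, in this order
- the shape of the row from first to last (rises, then falls / falls all the way / rises all the way / hardly changes / falls, then rises)

- in the second phase: J; everything else is in the first
- charges count per volume of the first phase; a concentration in a rate is the amount of a species over the volume of its own phase; every rate counts per litre of the first phase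
- the earlier runs hold the two phases in the same ratio of volumes as the flask asked about
- "hardly changes" means that all values lie within two and a half points (for a concentration: within two and a half percent of the largest)

Let us bracket alpha, the first point of the row. Both charges count per litre of the first phase, so if L and J react one for one, J is the limiting reagent in alpha and L can lose at most 12.0%; that is the loose bound from above, and zero is the loose bound from below.

To tighten it we need the loss constant of Q, k, defined as the first-order rate at which Q disappears. Between the last two south-east readings, L lost plus Q lost, over the mean Q, gives 0.826 min⁻¹. The half-life of Q in the south-east run, 0.839 min, is a reading, and it is short against 6.0 min. The same reckoning between the east readings at 2.00 min and 4.00 min gives 0.439 min⁻¹, a slower loss than in the south-east run, so the constant depends on the J charge and we reckon the lower bound with 0.826 min⁻¹ and the upper bound with 0.439 min⁻¹.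

The east run is nearly alpha, so we scale its last reading by the J charges and get Q of 3.66% at 4.00 min, with 2.85% of L still to be lost. Over the remaining time, Q alone keeps a factor 0.192 with the south-east constant and 0.416 with the east one. If the remaining L all reacted at once, its Q would decay with the rest, which gives the lower bound 1.25%. If it all reacted at the last moment, none of it would decay, and with the east factor for the Q already there this gives the upper bound 4.37%. We commit to the middle, 2.81%.

The forecast gives 0.8%, 2.8%, 5.5%, 7%, 5%, shape rises, then falls; its first point lies under our bracket, on the ground that “low charges have run out of J, so Q has been decaying for a while and is small”.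

The flask gives 2.05%, 3.97%, 7.56%, 11.2%, 7.16%, shape rises, then falls. Alpha lies inside the bracket, and the forecast held within its margin.

    Z ⇌ J, rate k1*([Z] - [J]/K1) per volume of the first phase (partition coefficient = 1.60, kL = 0.00700 s⁻¹)
    L + Z → Q (k = 0.310 L mol⁻¹ s⁻¹)
    Z + Q → G (k = 0.120 L mol⁻¹ s⁻¹)
    Q → X (k = 0.00840 s⁻¹)

The bracket also serves theta, started from its state at 3.00 min, where the two read constants give Q a reckoned factor of 0.0839 or 0.268 up to the end. With the L lost afterwards, the bounds are 3.27% and 20.2%, and theta ends at 7.16%. In alpha, the half-life of Q by the step from Q to X is 1.4 min, short against 6.0 min. At the end of alpha, that step uses Q 290 times faster than the step from Z + Q to G.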